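Assumption: licochalcone D has no stereogenic centre and is achiral, so "single enantiomer" is read as the single (E)-isomer of the Cα=Cβ double bond drawn in the SMILES.

## Structural features

Licochalcone D is a C6–C3–C6 chalcone. Ring A (ketone side) is a 4'-hydroxy-3'-prenylphenyl group and ring B (β side) is a 3,4-dihydroxy-2-methoxyphenyl group; they are joined by the three-carbon bridge C1'–C(=O)–Cα=Cβ–C1. There is no stereocentre; the only stereo-element is the E geometry of Cα=Cβ. Three groups are fragile. The prenyl olefin sits ortho to a free phenol and closes to a 2,2-dimethylchroman under acid. The ring B catechol oxidises in air, fastest in base. The enone is a Michael acceptor. The three adjacent oxygens on ring B are differentiated (O-2 methylated, O-3 and O-4 free), and the prenyl group must sit ortho to the ring A hydroxyl without allylic transposition. The real difficulty is therefore not a ring or a stereocentre but the union of two electron-rich, differently masked arenes through the enone, with the carbonyl on ring A and the alkene E, under conditions that the prenyl group tolerates. The key step exploits one feature: the carbonyl carbon is a single carbon at the oxidation level of carbon monoxide, flanked by C1' of ring A and by Cα of a vinyl arene. Both of its C–C bonds, C1'–C(=O) and C(=O)–Cα, can therefore be made in one operation from an aryl halide, CO and a styrene.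

## Logic of the disconnections

**12 ⇒ 11.** The three phenolic O–H bonds of 12 are traced back to three O–CH2 acetal bonds in 11. The cut is made there because free phenols would intercept the acyl–palladium state of the key step as aryl esters, and because the ring B catechol is air-sensitive in base. Nothing is gained in skeleton; the gain is a precursor inert to base, ylide and palladium. The forward step must cleave three acetals mildly enough to spare the prenyl olefin next to the newly freed 4'-hydroxyl.

**11 ⇒ 5 + 10 + 9 (key disconnection).** Two bonds are cut at once, C1'–C(=O) and C(=O)–Cα, so that the carbonyl carbon leaves as 10. In one sentence: a palladium-catalysed three-component carbonylative Heck union of 5, 10 and 9 builds the whole enone bridge. The cut is made there because the carbonyl carbon then needs no handle on either ring: ring A enters as a plain aryl iodide and ring B as a plain vinyl arene. The gain is that 11 falls into one ring A piece, one ring B piece and a one-carbon gas, fully convergent. The forward step must insert 10 before the alkene, deliver the acyl group to the terminal carbon of 9, eliminate to the E-alkene and ignore the prenyl olefin of 5.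

**9 ⇒ 8.** The C=CH2 bond of the vinyl group (the future Cβ=Cα) is cut back to the formyl C=O of 8. The reason is that the formyl group is what makes the oxygen pattern of ring B accessible (next paragraph), and a one-carbon olefination is the shortest link from it to the vinyl group. The forward step must be non-acidic so that the two acetals survive.

**8 ⇒ 7 ⇒ 6.** The O–CH3 bond at O-2 is cut, then the two O–CH2 bonds at O-3 and O-4. In 6 the hydroxyl at C-2 is held in a hydrogen bond to the formyl oxygen, which sets it apart from the other two. The gain is that three adjacent oxygens are differentiated in two steps from a commercial arene, with no C–O bond to the ring to be made. The forward steps must stop the double acetalisation at O-3/O-4 and then alkylate the chelated O-2.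

**5 ⇒ 4 ⇒ 1 + 2 (via 3).** The O–CH2 acetal bond on O-4' is cut, then the C3'–CH2 aryl–prenyl bond. In 1 the para position is occupied by iodine, so the only nucleophilic ring carbons of 3 are the two equivalent ortho ones. The iodine thus serves twice, as para blocker and as the handle for the key step. The forward step must favour C- over O-alkylation of 3, attack the primary carbon of 2 without allylic transposition, and stop at mono-alkylation.

## Other disconnections considered

Alternative 1: Cut Cα=Cβ (the first disconnection that comes to mind). The forward key step is a Claisen–Schmidt condensation of the acetophenone A1 with aldehyde 8 under hydroxide, converging on 11. It is rejected first because it is the default route and therefore fails the requirement for an unconventional key disconnection. Mechanistically, 8 carries ortho- and para-oxygen donors and should be a weak, hindered electrophile, so long exposure to concentrated hydroxide is to be expected. A1 also forces an acetyl group onto ring A from the start. It would be one step shorter (no methylenation). The preference for the chosen plan therefore rests on strategy, not step count: two bonds are made in one catalytic event under near-neutral conditions.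

Alternative 2: Cut Cβ–C1 of ring B. The forward key step is a Mizoroki–Heck arylation of the aryl vinyl ketone A2 with the aryl iodide A3, again converging on 11. A3 would need a regioselective iodination of a 1,2,3-trioxygenated benzene, where the two positions flanking the oxygen triad compete; the formyl group of 6 settles this regiochemistry for free. A3 is also ortho-substituted and electron-rich, so oxidative addition should be slow. A2 is a polymerisation-prone Michael acceptor that needs several steps from 5. The route would be longer and less convergent.

Alternative 3: Cut C1'–C(=O) only. The forward key step is an acyl substitution of the cinnamoyl Weinreb amide A4 by the aryllithium A5 (from 5 by iodine–lithium exchange), giving 11. The step count would be the same as in the chosen plan. However, it needs a stoichiometric organolithium at low temperature, competing 1,4-addition to the cinnamamide is possible, and only one of the two bonds at the carbonyl is formed in the key step. The chosen plan forms both catalytically and takes the carbonyl carbon from CO.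

Key step: step 6

## Route

Step 1
Reactants: 1 4-iodophenol; 2 1-bromo-3-methylbut-2-ene (prenyl bromide)
Product: 4 4-iodo-2-(3-methylbut-2-en-1-yl)phenol, via sodium 4-iodophenoxide 3 (not isolated)
Conditions: NaH (1.05 equiv), toluene, 0 °C to rt; then 2 (1.0 equiv), rt
Reagents that add atoms: none
Why: Ortho-selective C-alkylation of a phenoxide in a non-polar medium: the aggregated sodium ion pair shields oxygen and delivers the primary allylic bromide by SN2 (no allylic transposition) to an ortho carbon, the para position being blocked by iodine; tautomerisation restores the phenol.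

Step 2
Reactants: 4 4-iodo-2-(3-methylbut-2-en-1-yl)phenol
Product: 5 4-iodo-1-(methoxymethoxy)-2-(3-methylbut-2-en-1-yl)benzene
Conditions: MOMCl, i-Pr2NEt, CH2Cl2, 0 °C to rt
Reagents that add atoms: chloromethyl methyl ether, COCCl
Why: Standard O-alkylation of a phenol to its methoxymethyl ether; the aryl iodide and the prenyl olefin are inert to these conditions, and the mask keeps the phenol from acting as a nucleophile in step 6.

Step 3
Reactants: 6 2,3,4-trihydroxybenzaldehyde
Product: 7 2-hydroxy-3,4-bis(methoxymethoxy)benzaldehyde
Conditions: MOMCl (2.1 equiv), i-Pr2NEt (2.5 equiv), CH2Cl2/THF, 0 °C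
Reagents that add atoms: chloromethyl methyl ether, COCCl
Why: Regioselective O-alkylation: the 4-hydroxyl (para to the formyl group, most acidic) and then the 3-hydroxyl react, while the 2-hydroxyl is deactivated by its intramolecular hydrogen bond to the formyl oxygen, which the weakly polar medium preserves.

Step 4
Reactants: 7 2-hydroxy-3,4-bis(methoxymethoxy)benzaldehyde
Product: 8 2-methoxy-3,4-bis(methoxymethoxy)benzaldehyde
Conditions: MeI, K2CO3, DMF, rt to 40 °C
Reagents that add atoms: iodomethane, CI
Why: Williamson methylation of the remaining chelated phenol; carbonate in DMF breaks the hydrogen bond, and the aldehyde and acetals are stable to these conditions.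

Step 5
Reactants: 8 2-methoxy-3,4-bis(methoxymethoxy)benzaldehyde
Product: 9 1-ethenyl-2-methoxy-3,4-bis(methoxymethoxy)benzene
Conditions: Ph3PCH3Br, KOt-Bu, THF, 0 °C to rt
Reagents that add atoms: methyltriphenylphosphonium bromide, C[P+](c1ccccc1)(c1ccccc1)c1ccccc1.[Br-]
Why: Wittig methylenation with the non-stabilised ylide; the basic, non-acidic conditions leave both acetals intact, and the electron-rich styrene should be kept cold with a trace of BHT and used promptly.

Step 6
Reactants: 5 4-iodo-1-(methoxymethoxy)-2-(3-methylbut-2-en-1-yl)benzene; 9 1-ethenyl-2-methoxy-3,4-bis(methoxymethoxy)benzene; 10 carbon monoxide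
Product: 11 (2E)-3-[2-methoxy-3,4-bis(methoxymethoxy)phenyl]-1-[4-(methoxymethoxy)-3-(3-methylbut-2-en-1-yl)phenyl]prop-2-en-1-one
Conditions: 10 (10 bar), [Pd(cinnamyl)Cl]2 (2 mol%), BuPAd2 (6 mol%), Et3N (2 equiv), BHT (cat.), 1,4-dioxane, 100 °C
Reagents that add atoms: none
Why: Three-component carbonylative Heck reaction (carbonylative vinylation of an aryl iodide with a styrene), a known route to chalcones. Pd(0) adds oxidatively to the C–I bond of 5, CO inserts into the aryl–Pd bond, the vinyl group of 9 inserts into the resulting acyl–Pd bond with the acyl carbon going to the terminal CH2 and palladium to the benzylic carbon, and syn β-hydride elimination releases the enone while Et3N returns the palladium hydride to Pd(0). No ring is closed and no stereocentre is formed; the E geometry follows from syn β-hydride elimination through the rotamer with aryl and aroyl groups anti, and the conjugated E-enone is also the thermodynamic isomer. Carbonylation must precede alkene insertion: CO pressure and the fast migration of the electron-rich para-alkoxyaryl group to CO secure this against direct Heck arylation of the hindered ortho-substituted styrene. Acyl transfer to the terminal carbon is secured by sterics and by the benzylic stabilisation of the resulting alkylpalladium. The trisubstituted prenyl olefin is a poor insertion partner and sits meta to the palladated carbon, so it can neither compete with the vinyl group nor cyclise. With all phenols masked as acetals and no O–H or N–H nucleophile present, the acyl–palladium state has no path to an ester or amide.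

Step 7
Reactants: 11 (2E)-3-[2-methoxy-3,4-bis(methoxymethoxy)phenyl]-1-[4-(methoxymethoxy)-3-(3-methylbut-2-en-1-yl)phenyl]prop-2-en-1-one
Product: 12 licochalcone D, (2E)-3-(3,4-dihydroxy-2-methoxyphenyl)-1-[4-hydroxy-3-(3-methylbut-2-en-1-yl)phenyl]prop-2-en-1-one
Conditions: HCl (1.25 M in MeOH), MeOH, 0 °C to rt, Ar
Reagents that add atoms: none
Why: Acid-catalysed methanolysis of the three aryl methoxymethyl acetals (transacetalisation to dimethoxymethane); dilute acid at or below room temperature under argon should spare the prenyl olefin, the enone geometry and the catechol.

## Compound list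

1 | 4-iodophenol | Oc1ccc(I)cc1 | starting material
2 | 1-bromo-3-methylbut-2-ene (prenyl bromide) | CC(C)=CCBr | starting material
3 | sodium 4-iodophenoxide | [Na+].[O-]c1ccc(I)cc1 | intermediate (not isolated)
4 | 4-iodo-2-(3-methylbut-2-en-1-yl)phenol | CC(C)=CCc1cc(I)ccc1O | intermediate
5 | 4-iodo-1-(methoxymethoxy)-2-(3-methylbut-2-en-1-yl)benzene | COCOc1ccc(I)cc1CC=C(C)C | intermediate
6 | 2,3,4-trihydroxybenzaldehyde | O=Cc1ccc(O)c(O)c1O | starting material
7 | 2-hydroxy-3,4-bis(methoxymethoxy)benzaldehyde | COCOc1ccc(C=O)c(O)c1OCOC | intermediate
8 | 2-methoxy-3,4-bis(methoxymethoxy)benzaldehyde | COCOc1ccc(C=O)c(OC)c1OCOC | intermediate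
9 | 1-ethenyl-2-methoxy-3,4-bis(methoxymethoxy)benzene | COCOc1ccc(C=C)c(OC)c1OCOC | intermediate
10 | carbon monoxide | [C-]#[O+] | starting material
11 | (2E)-3-[2-methoxy-3,4-bis(methoxymethoxy)phenyl]-1-[4-(methoxymethoxy)-3-(3-methylbut-2-en-1-yl)phenyl]prop-2-en-1-one | COCOc1ccc(/C=C/C(=O)c2ccc(OCOC)c(CC=C(C)C)c2)c(OC)c1OCOC | intermediate
12 | licochalcone D, (2E)-3-(3,4-dihydroxy-2-methoxyphenyl)-1-[4-hydroxy-3-(3-methylbut-2-en-1-yl)phenyl]prop-2-en-1-one | COc1c(/C=C/C(=O)c2ccc(O)c(CC=C(C)C)c2)ccc(O)c1O | target

## Step count and least certain steps

Total step count: 7. Longest linear sequence: 5 steps (steps 3, 4, 5, 6, 7, from 6 to 12); the ring A branch (steps 1 and 2) joins at step 6.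

**Step 6 (key step).** The most likely failures are three. Direct, non-carbonylative Heck arylation may compete if CO insertion is outrun at low CO concentration. The electron-rich styrene may oligomerise thermally at 100 °C. Palladium hydride may walk the prenyl double bond into conjugation with ring A. All three come from the long lifetime of organopalladium states next to a hindered alkene partner. The fallback abandons the three-component union for a stepwise, stoichiometric construction of the same two bonds; it sets out from 8 and 5 and comes back at 11. Aldehyde 8 would be homologated with (triphenylphosphoranylidene)acetaldehyde in toluene at 80 °C to (2E)-3-[2-methoxy-3,4-bis(methoxymethoxy)phenyl]prop-2-enal F1. Iodide 5 would be converted with i-PrMgCl·LiCl in THF into [4-(methoxymethoxy)-3-(3-methylbut-2-en-1-yl)phenyl]magnesium chloride F2 (not isolated). 1,2-Addition of F2 to F1 at −78 to 0 °C should give racemic (2E)-3-[2-methoxy-3,4-bis(methoxymethoxy)phenyl]-1-[4-(methoxymethoxy)-3-(3-methylbut-2-en-1-yl)phenyl]prop-2-en-1-ol F3. Oxidation of this doubly activated allylic alcohol with MnO2 in CH2Cl2 should then give 11.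

**Step 1.** O-alkylation and a second ortho-alkylation may compete with the desired mono-C-alkylation, because the selectivity rests only on ion pairing in a heterogeneous medium. The fallback delivers the prenyl group by a sigmatropic shift instead of by direct C-alkylation; it sets out from 1 and comes back at 4. Phenol 1 would be O-alkylated with 3-chloro-3-methylbut-1-yne (DBU, cat. CuCl2, MeCN, 0 °C) to 1-iodo-4-[(2-methylbut-3-yn-2-yl)oxy]benzene F4. Semi-hydrogenation over Lindlar catalyst with quinoline should give 1-iodo-4-[(2-methylbut-3-en-2-yl)oxy]benzene F5. Heating F5 in N,N-diethylaniline at about 130 °C should bring about the aromatic Claisen rearrangement, in which the [3,3] shift places the unrearranged prenyl group on the ortho carbon and gives 4.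

**Step 3.** Regiocontrol may be lost: partial alkylation of the chelated 2-hydroxyl or incomplete alkylation of O-3 would give mixtures, because the discrimination rests on a hydrogen bond only. The fallback replaces selective protection by exhaustive protection and chelation-assisted selective deprotection; it sets out from 6 and comes back at 7. Aldehyde 6 would be fully alkylated (MOMCl in excess, NaH, DMF) to 2,3,4-tris(methoxymethoxy)benzaldehyde F6. Brief treatment with catalytic HCl in MeOH/THF at 0 °C, followed by aqueous work-up, should remove the acetal ortho to the formyl group first, since the neighbouring carbonyl oxygen assists its protonation and the freed phenol is stabilised by the hydrogen bond, giving 7.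

**Step 7.** Acid may trigger hydroalkoxylation of the prenyl olefin, either by cyclisation of the freed 4'-hydroxyl onto the protonated olefin (chroman formation) or by Markovnikov addition of methanol, before the last acetal is cleaved; the tertiary cation is easily reached. The fallback changes the protecting group to one removed by fluoride; it sets out from 8 and 4 and comes back at 12. Aldehyde 8 would be deprotected with methanolic HCl (no prenyl group is present at this stage) to 3,4-dihydroxy-2-methoxybenzaldehyde F7. Silylation (TBSCl, imidazole, DMF) should give 3,4-bis[(tert-butyldimethylsilyl)oxy]-2-methoxybenzaldehyde F8, and Wittig methylenation 1-ethenyl-2-methoxy-3,4-bis[(tert-butyldimethylsilyl)oxy]benzene F9. Phenol 4 would be silylated in the same way to tert-butyl[4-iodo-2-(3-methylbut-2-en-1-yl)phenoxy]dimethylsilane F10. The carbonylative Heck union of F10, 10 and F9 under the conditions of step 6 should give (2E)-3-{3,4-bis[(tert-butyldimethylsilyl)oxy]-2-methoxyphenyl}-1-{4-[(tert-butyldimethylsilyl)oxy]-3-(3-methylbut-2-en-1-yl)phenyl}prop-2-en-1-one F11. Desilylation with TBAF buffered with AcOH in THF at 0 °C should then give 12 without any acid strong enough to protonate the prenyl olefin.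

## Further compounds

F1 | step 6 | (2E)-3-[2-methoxy-3,4-bis(methoxymethoxy)phenyl]prop-2-enal | COCOc1ccc(/C=C/C=O)c(OC)c1OCOC
F2 | step 6 | [4-(methoxymethoxy)-3-(3-methylbut-2-en-1-yl)phenyl]magnesium chloride | COCOc1ccc([Mg]Cl)cc1CC=C(C)C
F3 | step 6 | racemic (2E)-3-[2-methoxy-3,4-bis(methoxymethoxy)phenyl]-1-[4-(methoxymethoxy)-3-(3-methylbut-2-en-1-yl)phenyl]prop-2-en-1-ol | COCOc1ccc(/C=C/C(O)c2ccc(OCOC)c(CC=C(C)C)c2)c(OC)c1OCOC
F4 | step 1 | 1-iodo-4-[(2-methylbut-3-yn-2-yl)oxy]benzene | CC(C)(C#C)Oc1ccc(I)cc1
F5 | step 1 | 1-iodo-4-[(2-methylbut-3-en-2-yl)oxy]benzene | CC(C)(C=C)Oc1ccc(I)cc1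
F6 | step 3 | 2,3,4-tris(methoxymethoxy)benzaldehyde | COCOc1ccc(C=O)c(OCOC)c1OCOC
F7 | step 7 | 3,4-dihydroxy-2-methoxybenzaldehyde | COc1c(C=O)ccc(O)c1O
F8 | step 7 | 3,4-bis[(tert-butyldimethylsilyl)oxy]-2-methoxybenzaldehyde | COc1c(C=O)ccc(O[Si](C)(C)C(C)(C)C)c1O[Si](C)(C)C(C)(C)C
F9 | step 7 | 1-ethenyl-2-methoxy-3,4-bis[(tert-butyldimethylsilyl)oxy]benzene | COc1c(C=C)ccc(O[Si](C)(C)C(C)(C)C)c1O[Si](C)(C)C(C)(C)C
F10 | step 7 | tert-butyl[4-iodo-2-(3-methylbut-2-en-1-yl)phenoxy]dimethylsilane | CC(C)=CCc1cc(I)ccc1O[Si](C)(C)C(C)(C)C
F11 | step 7 | (2E)-3-{3,4-bis[(tert-butyldimethylsilyl)oxy]-2-methoxyphenyl}-1-{4-[(tert-butyldimethylsilyl)oxy]-3-(3-methylbut-2-en-1-yl)phenyl}prop-2-en-1-one | COc1c(/C=C/C(=O)c2ccc(O[Si](C)(C)C(C)(C)C)c(CC=C(C)C)c2)ccc(O[Si](C)(C)C(C)(C)C)c1O[Si](C)(C)C(C)(C)C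
A1 | alternative 1 | 1-[4-(methoxymethoxy)-3-(3-methylbut-2-en-1-yl)phenyl]ethan-1-one | CC(=O)c1ccc(OCOC)c(CC=C(C)C)c1
A2 | alternative 2 | 1-[4-(methoxymethoxy)-3-(3-methylbut-2-en-1-yl)phenyl]prop-2-en-1-one | C=CC(=O)c1ccc(OCOC)c(CC=C(C)C)c1
A3 | alternative 2 | 1-iodo-2-methoxy-3,4-bis(methoxymethoxy)benzene | COc1c(I)ccc(OCOC)c1OCOC
A4 | alternative 3 | (2E)-N-methoxy-3-[2-methoxy-3,4-bis(methoxymethoxy)phenyl]-N-methylprop-2-enamide | COc1c(/C=C/C(=O)N(C)OC)ccc(OCOC)c1OCOC
A5 | alternative 3 | [4-(methoxymethoxy)-3-(3-methylbut-2-en-1-yl)phenyl]lithium | [Li]c1ccc(OCOC)c(CC=C(C)C)c1
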